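**Strategy.** Numbering: C1/C5 ring-fusion carbons, C2=C3, carbinol C4, C6–C10 around the seven-membered ring (C10 bears the methylidene), side chain C11, C12. The cyclopentene ring is disconnected at C1–C5 and C3–C4: reading C3 as a latent carbonyl and the C4–O/C6–O pair as a 1,3-diketone, both bonds form in one amine/N-heterocyclic-carbene Michael–crossed-benzoin cascade between acyclic β-diketone 13 (C4–C9 with C7, C11, C12 set) and bromodienal 17 (C1–C3, C10), which builds the five-membered ring and C1, C4, C5. A Nozaki–Hiyama–Kishi closure (C9–C10) then forms the seven-membered ring; the ketol carbonyl is removed via its enol triflate and C6 is reduced under chelation control.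

Key step: step 10

Remark: (R)-TRIP is assumed to direct the crotyl group to the Re face of the aliphatic aldehyde 2, as it does with aryl aldehydes.
Remark: 11 is written in its open-chain form; it equilibrates with its cyclic hemiketal.

Step 1
Reactants: 1 4-methylpent-3-en-1-ol
Product: 2 4-methylpent-3-enal
Conditions: DMP (1,1,1-triacetoxy-1,1-dihydro-1,2-benziodoxol-3(1H)-one), CH2Cl2, 0 °C; used crude
Reagents that add atoms: none
Why: Periodinane oxidation of the primary alcohol under near-neutral conditions should give the β,γ-unsaturated aldehyde without moving the trisubstituted alkene into conjugation; no stereocentre is formed.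

Step 2
Reactants: 2 4-methylpent-3-enal; 3 (Z)-crotylboronic acid pinacol ester
Product: 4 (3S,4S)-3,7-dimethylocta-1,6-dien-4-ol
Conditions: (R)-TRIP (5 mol %), 4 Å molecular sieves, toluene, −30 °C; aqueous NaHCO3 work-up
Reagents that add atoms: none
Why: Chiral-phosphoric-acid-catalysed asymmetric crotylboration: the (Z)-boronate reacts through a closed chair transition state (syn C11/C12) and the catalyst directs it to the Re face of the aldehyde, which should set C12 and C11 both as S.

Step 3
Reactants: 4 (3S,4S)-3,7-dimethylocta-1,6-dien-4-ol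
Product: 6 (3S,4S)-3,7-dimethyloct-6-ene-1,4-diol, via 9-borabicyclononane adduct 5 (not isolated)
Conditions: 9-BBN (2.2 equiv), THF, 0 → 23 °C; then NaOH, H2O2, 0 °C
Reagents that add atoms: hydrogen peroxide, OO
Why: Hydroboration–oxidation: the bulky borane should add anti-Markovnikov to the monosubstituted alkene only and leave the trisubstituted prenyl alkene; no new stereocentre.

Step 4
Reactants: 6 (3S,4S)-3,7-dimethyloct-6-ene-1,4-diol
Product: 8 (4S,5S)-4-methyl-5-(3-methylbut-2-en-1-yl)oxolan-2-one, via lactol 7 (not isolated)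
Conditions: TEMPO (20 mol %), PhI(OAc)2 (2.5 equiv), CH2Cl2, 23 °C
Reagents that add atoms: none
Why: Oxoammonium-mediated oxidative lactonisation: the primary alcohol is oxidised selectively, the aldehyde closes to lactol 7 and is oxidised on to the γ-lactone, in which methyl and prenyl are cis; the electron-rich alkene is not attacked.

Step 5
Reactants: 8 (4S,5S)-4-methyl-5-(3-methylbut-2-en-1-yl)oxolan-2-one; 9 tert-butyl(2-iodoethoxy)dimethylsilane
Product: 10 (3S,4S,5S)-3-[2-(tert-butyldimethylsilyloxy)ethyl]-4-methyl-5-(3-methylbut-2-en-1-yl)oxolan-2-one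
Conditions: LiN(iPr)2, THF, −78 °C; then 9, DMPU, −78 → −20 °C
Reagents that add atoms: none
Why: Lactone enolate alkylation: the iodide should enter anti to the cis-disposed C11 methyl and C12 prenyl groups, setting C7 (S) trans to the methyl by substrate control.

Step 6
Reactants: 10 (3S,4S,5S)-3-[2-(tert-butyldimethylsilyloxy)ethyl]-4-methyl-5-(3-methylbut-2-en-1-yl)oxolan-2-one
Product: 11 (3S,4S,5S)-3-[2-(tert-butyldimethylsilyloxy)ethyl]-5-hydroxy-4,8-dimethylnon-7-en-2-one
Conditions: MeLi (1.05 equiv), THF, −78 °C; AcOH quench at −78 °C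
Reagents that add atoms: methyllithium, [Li]C
Why: Mono-addition of an organolithium to a γ-lactone: the tetrahedral lithium lactolate is stable at −78 °C and collapses only on work-up, so the methyl ketone should form without over-addition and without touching C7.

Step 7
Reactants: 11 (3S,4S,5S)-3-[2-(tert-butyldimethylsilyloxy)ethyl]-5-hydroxy-4,8-dimethylnon-7-en-2-one
Product: 12 (4S,5S,6S)-6-acetyl-8-(tert-butyldimethylsilyloxy)-2,5-dimethyloct-2-en-4-yl acetate
Conditions: Ac2O, pyridine, DMAP (cat.), CH2Cl2, 0 → 23 °C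
Reagents that add atoms: acetic anhydride, CC(=O)OC(C)=O
Why: Nucleophile-catalysed acetylation of the secondary alcohol of the open-chain form installs the C12 acetate of the target and drains the hemiketal equilibrium.

Step 8
Reactants: 12 (4S,5S,6S)-6-acetyl-8-(tert-butyldimethylsilyloxy)-2,5-dimethyloct-2-en-4-yl acetate
Product: 13 (5S,6S,7S)-7-acetoxy-5-[2-(tert-butyldimethylsilyloxy)ethyl]-6,10-dimethylundec-9-ene-2,4-dione
Conditions: MgBr2·OEt2 (2.5 equiv), i-Pr2NEt (3 equiv), 1-acetyl-1H-benzotriazole (1.3 equiv), CH2Cl2, 23 °C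
Reagents that add atoms: 1-acetyl-1H-benzotriazole, CC(=O)n1nnc2ccccc12
Why: Soft-enolisation crossed Claisen acylation: the magnesium enolate forms at the unhindered methyl group and is C-acetylated by the acyl benzotriazole under conditions mild enough for the acetate, the silyl ether and the α-stereocentre C7.

Step 9
Reactants: 14 2-bromoprop-2-en-1-ol; 15 (triphenylphosphoranylidene)acetaldehyde
Product: 17 (2E)-4-bromopenta-2,4-dienal, via 2-bromoprop-2-enal 16 (not isolated)
Conditions: MnO2 (10 equiv), CH2Cl2, 23 °C, 15 (1.1 equiv) present from the start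
Reagents that add atoms: none
Why: Tandem allylic oxidation–Wittig olefination: the sensitive aldehyde 16 is trapped as it forms by the stabilised ylide, which should give the (E)-enal.

Step 10
Reactants: 13 (5S,6S,7S)-7-acetoxy-5-[2-(tert-butyldimethylsilyloxy)ethyl]-6,10-dimethylundec-9-ene-2,4-dione; 17 (2E)-4-bromopenta-2,4-dienal
Product: 19 (2R,3S,4R)-3-{(2S,3S,4S)-4-acetoxy-2-[2-(tert-butyldimethylsilyloxy)ethyl]-3,7-dimethyloct-6-enoyl}-4-(1-bromoethenyl)-2-hydroxy-2-methylcyclopentan-1-one, via keto aldehyde Michael adduct 18 (not isolated)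
Conditions: (S)-α,α-diphenylprolinol trimethylsilyl ether (20 mol %), 2-(pentafluorophenyl)-6,7-dihydro-5H-pyrrolo[2,1-c][1,2,4]triazol-2-ium tetrafluoroborate (10 mol %), NaOAc (10 mol %), CHCl3, 23 °C
Reagents that add atoms: none
Why: The secondary amine turns enal 17 into an iminium ion, to which the central carbon of the 1,3-diketone adds at the β-carbon (C1–C5) to give keto aldehyde 18; the triazolylidene then converts the freed aldehyde into an acyl-anion equivalent (carbene–aldehyde enaminol) that adds to the acetyl carbonyl (C3–C4) in an intramolecular crossed benzoin reaction. The closest known reaction type is the amine/N-heterocyclic-carbene multicatalytic Michael–benzoin formal (3+2) annulation of enals with 1,3-diketones. The cyclopentanone closes in a 5-exo-trig mode, C3 attacking the exocyclic C4=O. C1 (R) is set by the (S)-amine, which shields one face of the iminium; C4 is set in the hydrogen-bonded benzoin transition state, in which the azolium and the acetyl methyl should lie on the face away from the C1 bromovinyl group so that the hydroxyl ends cis to it; C5 stays epimerisable (1,3-diketone, then α to the C6 ketone) and should settle trans to C1. The step needs β- rather than δ-attack on the dienal, favoured by the larger LUMO coefficient at the β-carbon and by bromine donation into the terminal alkene, and benzoin closure on the acetyl rather than the C6 carbonyl, favoured by the α-branching at C7.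

Step 11
Reactants: 19 (2R,3S,4R)-3-{(2S,3S,4S)-4-acetoxy-2-[2-(tert-butyldimethylsilyloxy)ethyl]-3,7-dimethyloct-6-enoyl}-4-(1-bromoethenyl)-2-hydroxy-2-methylcyclopentan-1-one
Product: 20 (2R,3S,4R)-3-[(2S,3S,4S)-4-acetoxy-2-(2-hydroxyethyl)-3,7-dimethyloct-6-enoyl]-4-(1-bromoethenyl)-2-hydroxy-2-methylcyclopentan-1-one
Conditions: HF·pyridine, pyridine, THF, 0 → 23 °C
Reagents that add atoms: none
Why: Fluoride-mediated desilylation: buffered HF should cleave the primary silyl ether while the acetate, the tertiary ketol and the alkenyl bromide survive.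

Step 12
Reactants: 20 (2R,3S,4R)-3-[(2S,3S,4S)-4-acetoxy-2-(2-hydroxyethyl)-3,7-dimethyloct-6-enoyl]-4-(1-bromoethenyl)-2-hydroxy-2-methylcyclopentan-1-one
Product: 21 (2R,3S,4R)-3-[(2S,3S,4S)-4-acetoxy-3,7-dimethyl-2-(2-oxoethyl)oct-6-enoyl]-4-(1-bromoethenyl)-2-hydroxy-2-methylcyclopentan-1-one
Conditions: DMP, CH2Cl2, 0 °C
Reagents that add atoms: none
Why: Periodinane oxidation of the primary alcohol to the aldehyde; the tertiary alcohol cannot be oxidised and the near-neutral conditions should not epimerise C5 or C7.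

Step 13
Reactants: 21 (2R,3S,4R)-3-[(2S,3S,4S)-4-acetoxy-3,7-dimethyl-2-(2-oxoethyl)oct-6-enoyl]-4-(1-bromoethenyl)-2-hydroxy-2-methylcyclopentan-1-one
Product: 22 (1R,4R,5S,7S,9R)-7-[(2S,3S)-3-acetoxy-6-methylhept-5-en-2-yl]-4,9-dihydroxy-4-methyl-10-methylidenebicyclo[5.3.0]decane-3,6-dione (numbering of the strategy paragraph)
Conditions: CrCl2 (6 equiv), NiCl2 (2 mol %), DMSO, 23 °C, high dilution
Reagents that add atoms: none
Why: Intramolecular Nozaki–Hiyama–Kishi reaction: the alkenylchromium formed from the 2-bromoalkene adds to the aldehyde only (ketones are spared) and closes the seven-membered ring in a 7-exo-trig mode; allylic 1,3-strain with the emerging exocyclic methylene should hold the C9–O bond pseudo-axial while the C7 side chain stays pseudo-equatorial, giving the 7,9-trans alcohol (C9 R).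

Step 14
Reactants: 22 (1R,4R,5S,7S,9R)-7-[(2S,3S)-3-acetoxy-6-methylhept-5-en-2-yl]-4,9-dihydroxy-4-methyl-10-methylidenebicyclo[5.3.0]decane-3,6-dione
Product: 23 4,9-bis(triethylsilyl) ether of 22, (1R,4R,5S,7S,9R)
Conditions: Et3SiOTf (3 equiv), 2,6-lutidine, CH2Cl2, −78 → 0 °C
Reagents that add atoms: triethylsilyl trifluoromethanesulfonate, CC[Si](CC)(CC)OS(=O)(=O)C(F)(F)F
Why: Silyl triflate silylation caps the allylic alcohol and the tertiary aldol-type alcohol, which blocks retro-aldol cleavage and ketol shift before strong base is used.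

Step 15
Reactants: 23 4,9-bis(triethylsilyl) ether of 22
Product: 24 (1R,4R,5S,7S,9R)-3-(trifluoromethylsulfonyloxy)-2-ene-6-one bis(triethylsilyl) ether (C3 enol triflate of 23)
Conditions: KN(SiMe3)2 (1.1 equiv), THF, −78 °C; PhNTf2, −78 → 0 °C
Reagents that add atoms: N-phenylbis(trifluoromethanesulfonimide), O=S(=O)(N(c1ccccc1)S(=O)(=O)C(F)(F)F)C(F)(F)F
Why: Kinetic enolisation and O-triflation: the hindered amide base should take the unhindered C2 methylene proton of the cyclopentanone in preference to the methine protons flanking the C6 ketone and to the acetate, and the enolate is trapped as the C2=C3 enol triflate.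

Step 16
Reactants: 24 C3 enol triflate
Product: 25 (1R,4S,5S,7S,9R)-7-[(2S,3S)-3-acetoxy-6-methylhept-5-en-2-yl]-4-methyl-10-methylidene-4,9-bis(triethylsilyloxy)bicyclo[5.3.0]dec-2-en-6-one
Conditions: Pd(OAc)2 (5 mol %), PPh3 (10 mol %), Bu3N, HCO2H, DMF, 60 °C
Reagents that add atoms: none
Why: Palladium-catalysed formate reduction of an enol triflate (oxidative addition, formate exchange, decarboxylation, reductive elimination) replaces the triflate by hydrogen and leaves the C2=C3 alkene next to the C4 silyl ether.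

Step 17
Reactants: 25 bis(triethylsilyl) ether of the dienone
Product: 26 (1R,4S,5S,7S,9R)-7-[(2S,3S)-3-acetoxy-6-methylhept-5-en-2-yl]-4,9-dihydroxy-4-methyl-10-methylidenebicyclo[5.3.0]dec-2-en-6-one
Conditions: HF·pyridine, pyridine, THF, 0 → 23 °C
Reagents that add atoms: none
Why: Fluoride-mediated cleavage of both silyl ethers under buffered conditions that should neither ionise the tertiary allylic alcohol nor cleave the acetate.

Step 18
Reactants: 26 dihydroxy ketone
Product: 27 CNP0126182.2, (1R,4S,5R,6R,7S,9R)-7-[(2S,3S)-3-acetoxy-6-methylhept-5-en-2-yl]-4-methyl-10-methylidenebicyclo[5.3.0]dec-2-ene-4,6,9-triol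
Conditions: Et2BOMe (1.1 equiv), THF/MeOH 4:1, −78 °C; NaBH4; AcOH, then repeated evaporation from MeOH
Reagents that add atoms: none
Why: Narasaka–Prasad reduction: the boron reagent ties the C4 hydroxyl and the C6 carbonyl into a six-membered chelate and external hydride attacks it axially, which should give the 4,6-syn diol, that is C6 (R) with its hydroxyl cis to H5.

**Compound list**

1 | 4-methylpent-3-en-1-ol | CC(C)=CCCO | starting material
2 | 4-methylpent-3-enal | CC(C)=CCC=O | intermediate
3 | (Z)-crotylboronic acid pinacol ester, 2-[(2Z)-but-2-en-1-yl]-4,4,5,5-tetramethyl-1,3,2-dioxaborolane | C/C=C\CB1OC(C)(C)C(C)(C)O1 | starting material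
4 | (3S,4S)-3,7-dimethylocta-1,6-dien-4-ol | C=C[C@H](C)[C@@H](O)CC=C(C)C | intermediate
5 | 9-borabicyclononane adduct of 4 (C1 alkylborane and O-borinate) | C(C[C@H](C)[C@@H](OB1C2CCCC1CCC2)CC=C(C)C)B1C2CCCC1CCC2 | intermediate
6 | (3S,4S)-3,7-dimethyloct-6-ene-1,4-diol | OCC[C@H](C)[C@@H](O)CC=C(C)C | intermediate
7 | (4S,5S)-4-methyl-5-(3-methylbut-2-en-1-yl)oxolan-2-ol (lactol, both anomers) | OC1C[C@H](C)[C@H](CC=C(C)C)O1 | intermediate
8 | (4S,5S)-4-methyl-5-(3-methylbut-2-en-1-yl)oxolan-2-one (methyl and prenyl cis) | O=C1C[C@H](C)[C@H](CC=C(C)C)O1 | intermediate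
9 | tert-butyl(2-iodoethoxy)dimethylsilane | CC(C)(C)[Si](C)(C)OCCI | starting material
10 | (3S,4S,5S)-3-[2-(tert-butyldimethylsilyloxy)ethyl]-4-methyl-5-(3-methylbut-2-en-1-yl)oxolan-2-one | O=C1[C@@H](CCO[Si](C)(C)C(C)(C)C)[C@H](C)[C@H](CC=C(C)C)O1 | intermediate
11 | (3S,4S,5S)-3-[2-(tert-butyldimethylsilyloxy)ethyl]-5-hydroxy-4,8-dimethylnon-7-en-2-one | CC(=O)[C@@H](CCO[Si](C)(C)C(C)(C)C)[C@H](C)[C@@H](O)CC=C(C)C | intermediate
12 | (4S,5S,6S)-6-acetyl-8-(tert-butyldimethylsilyloxy)-2,5-dimethyloct-2-en-4-yl acetate | CC(=O)[C@@H](CCO[Si](C)(C)C(C)(C)C)[C@H](C)[C@@H](OC(C)=O)CC=C(C)C | intermediate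
13 | (5S,6S,7S)-7-acetoxy-5-[2-(tert-butyldimethylsilyloxy)ethyl]-6,10-dimethylundec-9-ene-2,4-dione | CC(=O)CC(=O)[C@@H](CCO[Si](C)(C)C(C)(C)C)[C@H](C)[C@@H](OC(C)=O)CC=C(C)C | intermediate
14 | 2-bromoprop-2-en-1-ol | OCC(Br)=C | starting material
15 | (triphenylphosphoranylidene)acetaldehyde | O=CC=P(c1ccccc1)(c1ccccc1)c1ccccc1 | starting material
16 | 2-bromoprop-2-enal | O=CC(Br)=C | intermediate
17 | (2E)-4-bromopenta-2,4-dienal | O=C/C=C/C(Br)=C | intermediate
18 | (3R)-4-{(2S,3S,4S)-4-acetoxy-2-[2-(tert-butyldimethylsilyloxy)ethyl]-3,7-dimethyloct-6-enoyl}-3-(1-bromoethenyl)-5-oxohexanal (C4 of the hexanal epimerisable) | O=CC[C@@H](C(Br)=C)C(C(C)=O)C(=O)[C@@H](CCO[Si](C)(C)C(C)(C)C)[C@H](C)[C@@H](OC(C)=O)CC=C(C)C | intermediate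
19 | (2R,3S,4R)-3-{(2S,3S,4S)-4-acetoxy-2-[2-(tert-butyldimethylsilyloxy)ethyl]-3,7-dimethyloct-6-enoyl}-4-(1-bromoethenyl)-2-hydroxy-2-methylcyclopentan-1-one | O=C1C[C@@H](C(Br)=C)[C@H](C(=O)[C@@H](CCO[Si](C)(C)C(C)(C)C)[C@H](C)[C@@H](OC(C)=O)CC=C(C)C)[C@@]1(C)O | intermediate
20 | (2R,3S,4R)-3-[(2S,3S,4S)-4-acetoxy-2-(2-hydroxyethyl)-3,7-dimethyloct-6-enoyl]-4-(1-bromoethenyl)-2-hydroxy-2-methylcyclopentan-1-one | O=C1C[C@@H](C(Br)=C)[C@H](C(=O)[C@@H](CCO)[C@H](C)[C@@H](OC(C)=O)CC=C(C)C)[C@@]1(C)O | intermediate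
21 | (2R,3S,4R)-3-[(2S,3S,4S)-4-acetoxy-3,7-dimethyl-2-(2-oxoethyl)oct-6-enoyl]-4-(1-bromoethenyl)-2-hydroxy-2-methylcyclopentan-1-one | O=C1C[C@@H](C(Br)=C)[C@H](C(=O)[C@@H](CC=O)[C@H](C)[C@@H](OC(C)=O)CC=C(C)C)[C@@]1(C)O | intermediate
22 | (1R,4R,5S,7S,9R)-7-[(2S,3S)-3-acetoxy-6-methylhept-5-en-2-yl]-4,9-dihydroxy-4-methyl-10-methylidenebicyclo[5.3.0]decane-3,6-dione (trans-fused; numbering of the strategy paragraph) | C=C1[C@H](O)C[C@@H]([C@H](C)[C@H](CC=C(C)C)OC(C)=O)C(=O)[C@H]2[C@H]1CC(=O)[C@]2(C)O | intermediate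
23 | 4,9-bis(triethylsilyl) ether of 22 | C=C1[C@H](O[Si](CC)(CC)CC)C[C@@H]([C@H](C)[C@H](CC=C(C)C)OC(C)=O)C(=O)[C@H]2[C@H]1CC(=O)[C@]2(C)O[Si](CC)(CC)CC | intermediate
24 | C3 enol triflate of 23 (C2=C3, 3-trifluoromethylsulfonyloxy, C6 ketone) | C=C1[C@H](O[Si](CC)(CC)CC)C[C@@H]([C@H](C)[C@H](CC=C(C)C)OC(C)=O)C(=O)[C@H]2[C@H]1C=C(OS(=O)(=O)C(F)(F)F)[C@]2(C)O[Si](CC)(CC)CC | intermediate
25 | (1R,4S,5S,7S,9R)-7-[(2S,3S)-3-acetoxy-6-methylhept-5-en-2-yl]-4-methyl-10-methylidene-4,9-bis(triethylsilyloxy)bicyclo[5.3.0]dec-2-en-6-one | C=C1[C@H](O[Si](CC)(CC)CC)C[C@@H]([C@H](C)[C@H](CC=C(C)C)OC(C)=O)C(=O)[C@H]2[C@H]1C=C[C@]2(C)O[Si](CC)(CC)CC | intermediate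
26 | (1R,4S,5S,7S,9R)-7-[(2S,3S)-3-acetoxy-6-methylhept-5-en-2-yl]-4,9-dihydroxy-4-methyl-10-methylidenebicyclo[5.3.0]dec-2-en-6-one | C=C1[C@H](O)C[C@@H]([C@H](C)[C@H](CC=C(C)C)OC(C)=O)C(=O)[C@H]2[C@H]1C=C[C@]2(C)O | intermediate
27 | CNP0126182.2, (1R,4S,5R,6R,7S,9R)-7-[(2S,3S)-3-acetoxy-6-methylhept-5-en-2-yl]-4-methyl-10-methylidenebicyclo[5.3.0]dec-2-ene-4,6,9-triol | C=C1[C@H](O)C[C@@H]([C@H](C)[C@H](CC=C(C)C)OC(C)=O)[C@@H](O)[C@H]2[C@H]1C=C[C@]2(C)O | target

**Step count and risks**

Total: 18 steps (steps 1–8 to diketone 13, step 9 to enal 17, steps 10–18). Longest linear sequence: 17 steps (1–8 and 10–18).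

Step 10. The benzoin ring closure may add to the other face of the acetyl carbonyl, leaving the C4 hydroxyl trans to the bromovinyl group, and some diketone may add to the terminal diene carbon. The fallback sets out from 13 and 17 under the same cascade and accepts the C4-epimeric ketol F1. F1 is treated with SmI2 in THF at −78 °C, which cleaves the tertiary C4–O bond of the α-hydroxy ketone and leaves the samarium enolate (C3=C4). 2-(Phenylsulfonyl)-3-phenyloxaziridine is then added to the same flask and hydroxylates the enolate from the face anti to the C5 acyl group. This resets C4 by enolate oxidation instead of by benzoin face selection and returns to the route at 19.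

Step 13. The alkenylchromium may add to the wrong face of the aldehyde during ring closure, and slow closure would let protodebromination compete. The fallback sets out from 21, which is cyclised under the same conditions to the C9-epimeric alcohol F2. F2 is inverted by a Mitsunobu reaction with chloroacetic acid (PPh3, diisopropyl azodicarboxylate, THF, 0 °C) to the 9-O-chloroacetate F3. Thiourea and NaHCO3 in EtOH then remove the chloroacetyl group in the presence of the acetate, and the route is rejoined at 22.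

Step 18. The hindered tertiary alcohol may fail to form the boron chelate, so that hydride arrives from the β-face and gives the C6 epimer. The fallback sets out from 25 and reduces the ketone before desilylation, with LiBH(s-Bu)3 in THF at −78 °C. There the β-face is screened by the C4 silyl ether and the C7 side chain (steric approach control), which should give the 6β-alcohol bis(triethylsilyl) ether F4. HF·pyridine then removes both silyl groups and the route is rejoined at 27.

Further compounds
F1 | step 10 | (2S,3S,4R)-3-{(2S,3S,4S)-4-acetoxy-2-[2-(tert-butyldimethylsilyloxy)ethyl]-3,7-dimethyloct-6-enoyl}-4-(1-bromoethenyl)-2-hydroxy-2-methylcyclopentan-1-one (C4 epimer of 19) | O=C1C[C@@H](C(Br)=C)[C@H](C(=O)[C@@H](CCO[Si](C)(C)C(C)(C)C)[C@H](C)[C@@H](OC(C)=O)CC=C(C)C)[C@]1(C)O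
F2 | step 13 | (1R,4R,5S,7S,9S)-7-[(2S,3S)-3-acetoxy-6-methylhept-5-en-2-yl]-4,9-dihydroxy-4-methyl-10-methylidenebicyclo[5.3.0]decane-3,6-dione (C9 epimer of 22) | C=C1[C@@H](O)C[C@@H]([C@H](C)[C@H](CC=C(C)C)OC(C)=O)C(=O)[C@H]2[C@H]1CC(=O)[C@]2(C)O
F3 | step 13 | 9-O-chloroacetate of 22, (1R,4R,5S,7S,9R) | C=C1[C@H](OC(=O)CCl)C[C@@H]([C@H](C)[C@H](CC=C(C)C)OC(C)=O)C(=O)[C@H]2[C@H]1CC(=O)[C@]2(C)O
F4 | step 18 | 4,9-bis(triethylsilyl) ether of 27, (1R,4S,5R,6R,7S,9R) | C=C1[C@H](O[Si](CC)(CC)CC)C[C@@H]([C@H](C)[C@H](CC=C(C)C)OC(C)=O)[C@@H](O)[C@H]2[C@H]1C=C[C@]2(C)O[Si](CC)(CC)CC
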